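**Retrosynthetic overview**
1. Target 23 ⇐ 6-ketone 22 by a late electron-transfer reduction that gives the equatorial 6α-OH; the C6 carbonyl is kept until then because it drives the key step.
2. Ring B (C5, C6, C7, C8, C9, C10) is opened at C9–C10, the bond between the neopentyl C9 and quaternary C10: 22 ⇐ 9,10-seco thionocarbonate 21. Enabling feature: the C6 oxygen stands 1,3 to C10, so as C6=O inside the tether C9–C8–C7–C6(=O)–C5=C10 it polarises the tetrasubstituted ring-A alkene for 6-endo attack at C10, while quaternary C8 and the trans-fused oxocene hold ring C as a locked chair beside the C9 radical.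
3. 21 ⇐ Weinreb amide 15 (ring C plus oxocene, carrying C8, C13, C14 and a C9 hydroxyl as traceless radical handle) + vinyllithium 19 (ring A, achiral).
4. 15 ⇐ oxocene ketone 7 (double alkylation at C8 with the C11=C12 enone as blocking group) ⇐ ring-closing metathesis ⇐ epoxide 3 (Shi epoxidation and trans-diaxial cuprate opening set C13 and C14) ⇐ triflate 1.
5. Order of ring formation: ring C (bought in 1), oxocene (step 5), ring A (bought in 16, joined in step 13), ring B last (step 15).

Key step: step 15

Remark on the chemistry: cheilanthane numbering of the target is used for all intermediates (ring A C1–C5, C10; ring B C5–C10; ring C C8, C9, C11–C14; oxocene O, C13–C19 with the methyl on C17), β is the face of the C13 methyl, and the Shi ketone antipode is assumed to be the one that delivers oxygen to the α face of alkene 2.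

**Step 1**
Reactants: 1 1,4-dioxaspiro[4.5]dec-7-en-8-yl trifluoromethanesulfonate
Product: 2 8-methyl-1,4-dioxaspiro[4.5]dec-7-ene
Conditions: MeMgBr, Fe(acac)3 (5 mol %), THF/NMP, −30 to 0 °C
Reagents that add atoms: methylmagnesium bromide, C[Mg]Br
Why: Iron-catalysed Kumada-type cross-coupling of an alkenyl triflate with MeMgBr replaces OTf by methyl without touching the ketal and fixes the trisubstituted C13=C14 alkene.

**Step 2**
Reactants: 2 8-methyl-1,4-dioxaspiro[4.5]dec-7-ene
Product: 3 (1'R,6'S)-6'-methylspiro[1,3-dioxolane-2,3'-[7]oxabicyclo[4.1.0]heptane] (α-epoxide)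
Conditions: fructose-derived Shi ketone (30 mol %), Oxone (2KHSO5·KHSO4·K2SO4), K2CO3, Bu4NHSO4, MeCN/dimethoxymethane, aqueous buffer pH 10.5, 0 °C
Reagents that add atoms: potassium peroxymonosulfate, [K+].[O-]S(=O)(=O)OO
Why: Shi asymmetric epoxidation (chiral dioxirane, spiro transition state) of the trisubstituted alkene sets C13 and C14 as the α-epoxide, in the facial sense known for 1-substituted cyclohexenes, and the basic buffer preserves the ketal.

**Step 3**
Reactants: 3 α-epoxide
Product: 4 (7S,8S)-8-methyl-7-(3-methylbut-3-en-1-yl)-1,4-dioxaspiro[4.5]decan-8-ol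
Conditions: (3-methylbut-3-en-1-yl)magnesium bromide (made from 4-bromo-2-methylbut-1-ene and Mg in THF), CuI (20 mol %), THF, −30 to 0 °C; aq. NH4Cl
Reagents that add atoms: (3-methylbut-3-en-1-yl)magnesium bromide, C=C(C)CC[Mg]Br
Why: Copper-catalysed Grignard opening of a trisubstituted epoxide occurs at the secondary carbon C14 with inversion (trans-diaxial, Fürst–Plattner rule), which places the side chain β and trans to the retained 13α-oxygen as the trans oxocene fusion requires.

**Step 4**
Reactants: 4 tertiary alcohol
Product: 5 (7S,8S)-8-methyl-7-(3-methylbut-3-en-1-yl)-8-(prop-2-en-1-yloxy)-1,4-dioxaspiro[4.5]decane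
Conditions: KH, allyl bromide, Bu4NI (cat.), THF, 0 °C to rt
Reagents that add atoms: allyl bromide, C=CCBr
Why: Williamson etherification of the tertiary potassium alkoxide with a reactive allylic bromide should be clean because no enolisable carbonyl is present at this stage.

**Step 5**
Reactants: 5 diene
Product: 6 trans-fused oxocene ketal (ethylene ketal of 7)
Conditions: second-generation Grubbs catalyst RuCl2(=CHPh)(H2IMes)(PCy3) (10 mol %), 1,4-benzoquinone (20 mol %), CH2Cl2 (2 mM), 40 °C
Reagents that add atoms: none
Why: Ring-closing metathesis between the allyl ether (initiation site) and the 1,1-disubstituted alkene releases ethene and closes the eight-membered ether; the trans-diequatorial C13–O and C14–C15 bonds pre-organise the chains and the ring size enforces the Z trisubstituted alkene.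

**Step 6**
Reactants: 6 oxocene ketal
Product: 7 (3Z,6aS,10aS)-4,10a-dimethyl-2,5,6,6a,7,9,10,10a-octahydro-8H-1-benzoxocin-8-one (C9 ketone)
Conditions: PPTS (0.2 equiv), THF/H2O 4:1, 55 °C
Reagents that add atoms: water, O
Why: Mild acid-catalysed ketal hydrolysis unmasks the C9 ketone while the weakly acidic medium leaves the tertiary allylic ether intact.

**Step 7**
Reactants: 7 oxocene ketone
Product: 9 oxocene-fused cyclohexenone (C9 ketone; C11=C12), via lithium enolate 8 (not isolated)
Conditions: LiN(i-Pr)2, THF, −78 °C; then N-tert-butylbenzenesulfinimidoyl chloride, −78 °C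
Reagents that add atoms: none
Why: Kinetic deprotonation should occur at C11, the α-carbon remote from the ring-fusion carbon C14 (the preference shown toward C2 by trans-fused 3-keto steroids), and Mukaiyama dehydrogenation of the enolate gives the C11=C12 enone that blocks this side for the alkylations.

**Step 8**
Reactants: 9 enone
Product: 11 8-methyl enone (8α-methyl expected), via lithium dienolate 10 (not isolated)
Conditions: LiN(i-Pr)2, THF, −78 °C; then MeI, −78 to −40 °C
Reagents that add atoms: iodomethane, CI
Why: Alkylation of the cross-conjugated α′-enolate of an enone is regiospecific because C8 is the only enolisable position (C13 is quaternary), and the configuration of the new methine is irrelevant since it is enolised again in step 9.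

**Step 9**
Reactants: 11 8-methyl enone
Product: 13 Weinreb amide enone (8β-methyl; 8α-CH2C(O)N(OMe)Me), via lithium dienolate 12 (not isolated)
Conditions: LiN(i-Pr)2, THF/DMPU, −78 °C; then BrCH2C(O)N(OMe)Me, −78 to 0 °C
Reagents that add atoms: 2-bromo-N-methoxy-N-methylacetamide, BrCC(=O)N(C)OC
Why: Enolate alkylation creates the C8 quaternary centre, the electrophile entering from the α face, anti to the pseudoaxial 13β-methyl and the 14β chain (the sense known for C4 alkylation of angular-methyl decalone enolates), so the methyl ends β.

**Step 10**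
Reactants: 13 Weinreb amide enone
Product: 14 saturated keto amide (C9 ketone)
Conditions: [(Ph3P)CuH]6 (0.4 equiv), H2O (2 equiv), benzene, rt
Reagents that add atoms: none
Why: Copper hydride conjugate reduction removes the blocking C11=C12 bond selectively in the presence of the isolated trisubstituted alkene and the Weinreb amide, and unlike a dissolving-metal reduction it cannot expel the γ-alkoxy group.

**Step 11**
Reactants: 14 saturated keto amide
Product: 15 hydroxy amide (9β-OH expected)
Conditions: NaBH4, MeOH, 0 °C
Reagents that add atoms: none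
Why: Borohydride reduction of the ketone (axial attack beside quaternary C8 should give mainly the equatorial 9β-alcohol, either epimer being usable because C9 later becomes a radical) leaves the Weinreb amide untouched.

**Step 12**
Reactants: 16 2,2,6-trimethylcyclohexanone; 17 2,4,6-triisopropylbenzenesulfonohydrazide
Product: 18 2,2,6-trimethylcyclohexanone 2,4,6-triisopropylbenzenesulfonylhydrazone
Conditions: MeOH, HCl (cat.), rt
Reagents that add atoms: none
Why: Acid-catalysed hydrazone condensation gives the Shapiro precursor, and the stereocentre of racemic 16 is destroyed in step 13.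

**Step 13**
Reactants: 18 trisylhydrazone (3.5 equiv); 15 hydroxy amide
Product: 20 9β-hydroxy-13α,19-epoxy-9,10-secocheilantha-5(10),17-dien-6-one, via 2,6,6-trimethylcyclohex-1-en-1-yllithium 19 (not isolated)
Conditions: n-BuLi (7 equiv), TMEDA, hexane/THF, −78 to 0 °C (N2 evolution); then 15, THF, −78 to 0 °C; aq. NH4Cl
Reagents that add atoms: none
Why: The Shapiro reaction (dianion at the only α-C–H, loss of sulfinate and N2) generates the tetrasubstituted vinyllithium, which acylates the Weinreb amide once through the chelated tetrahedral intermediate (Weinreb ketone synthesis) after one equivalent has deprotonated the C9 hydroxyl.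

**Step 14**
Reactants: 20 hydroxy enone
Product: 21 O-phenyl thionocarbonate of 20 (radical precursor at C9)
Conditions: PhOC(S)Cl, pyridine, DMAP (cat.), CH2Cl2, rt
Reagents that add atoms: O-phenyl chlorothionoformate, S=C(Cl)Oc1ccccc1
Why: DMAP-catalysed thioacylation of the secondary alcohol installs the Barton–McCombie leaving group under non-enolising conditions that spare the hindered enone.

**Step 15**
Reactants: 21 thionocarbonate
Product: 22 13α,19-epoxycheilanth-17-en-6-one (5αH; 9αH; 8β-Me; 10β-Me)
Conditions: Bu3SnH (1.3 equiv) and AIBN (0.2 equiv) added by syringe pump over 10 h to 21 (2 mM) in benzene, 80 °C; then DBU, rt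
Reagents that add atoms: none
Why: Bu3Sn• adds to the thiocarbonyl sulfur and β-scission releases the secondary C9 radical, which adds to C10 of the C6(=O)–C5=C10 enone; the resulting C5 α-keto radical abstracts hydrogen from the stannane and carries the chain. The closest known reaction type is a Barton–McCombie-initiated radical cyclisation, here a 6-endo-trig radical conjugate addition to an enone whose carbonyl lies in the tether, the manifold by which polyene-type radical cyclisations deliver trans-decalins. Ring B closes 6-endo-trig through a chair-like transition state (C9, C8, C7, C6, C5, C10), and 5-exo attack at C5 is disfavoured because C5 is the α-carbon of the enone and would become a spiro centre next to the gem-dimethyl group. C9 is set by the locked chair of ring C (trans-fused oxocene, C7 equatorial on C8), which makes the new bond equatorial and gives 9α-H; C10 is set by the ring-A alkene geometry, since the methyl cis to C6 must become axial in the chair and hence syn to the 8β-methyl (10β-Me); C5 is set by hydrogen transfer to the α face opposite both axial methyls, and DBU equilibration through the C6 enolate secures the trans A/B fusion. The step needs cyclisation to outrun direct reduction of the C9 radical, which the low stationary stannane concentration should secure, and it needs chemoselectivity, which rests on the thiocarbonyl being the best stannyl-radical acceptor, on the isolated C17=C18 alkene being inert to a nucleophilic alkyl radical and held out of reach by the trans ring fusion, and on quaternary C8 blocking any elimination pathway.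

**Step 16**
Reactants: 22 tetracyclic 6-ketone
Product: 23 13α,19-epoxycheilanth-17-en-6α-ol (target)
Conditions: SmI2 (3 equiv), H2O, Et3N, THF, 0 °C, 5 min
Reagents that add atoms: none
Why: Electron-transfer reduction of the ketone by samarium diiodide with water and amine passes through a ketyl and carbanion that protonate to the more stable equatorial alcohol, so the 6α-OH should result where hydride reagents attacking the open α face would give the axial 6β-epimer, and the short reaction time should spare the trisubstituted allylic ether.

**Compound list**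
1 | 1,4-dioxaspiro[4.5]dec-7-en-8-yl trifluoromethanesulfonate | O=S(=O)(OC1=CCC2(CC1)OCCO2)C(F)(F)F | starting material
2 | 8-methyl-1,4-dioxaspiro[4.5]dec-7-ene | CC1=CCC2(CC1)OCCO2 | intermediate
3 | (1'R,6'S)-6'-methylspiro[1,3-dioxolane-2,3'-[7]oxabicyclo[4.1.0]heptane] | C[C@]12CCC3(OCCO3)C[C@H]1O2 | intermediate
4 | (7S,8S)-8-methyl-7-(3-methylbut-3-en-1-yl)-1,4-dioxaspiro[4.5]decan-8-ol | O[C@@]1(C)CCC2(OCCO2)C[C@@H]1CCC(C)=C | intermediate
5 | (7S,8S)-8-methyl-7-(3-methylbut-3-en-1-yl)-8-(prop-2-en-1-yloxy)-1,4-dioxaspiro[4.5]decane | C=CCO[C@@]1(C)CCC2(OCCO2)C[C@@H]1CCC(C)=C | intermediate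
6 | ethylene ketal of 7 (trans-fused Z-oxocene; 13β-Me, 13α-O, 14α-H) | C/C1=C/CO[C@@]2(C)CCC3(OCCO3)C[C@@H]2CC1 | intermediate
7 | (3Z,6aS,10aS)-4,10a-dimethyl-2,5,6,6a,7,9,10,10a-octahydro-8H-1-benzoxocin-8-one (C9 ketone) | C/C1=C/CO[C@@]2(C)CCC(=O)C[C@@H]2CC1 | intermediate
8 | lithium enolate of 7 (C9=C11) | C/C1=C/CO[C@@]2(C)CC=C(O[Li])C[C@@H]2CC1 | intermediate (not isolated)
9 | 4,10a-dimethyl-2,5,6,6a,7,10a-hexahydro-8H-1-benzoxocin-8-one (C9 ketone, C11=C12; 13β-Me, 13α-O, 14α-H) | C/C1=C/CO[C@@]2(C)C=CC(=O)C[C@@H]2CC1 | intermediate
10 | lithium cross-conjugated dienolate of 9 (C8=C9) | C/C1=C/CO[C@@]2(C)C=CC(O[Li])=C[C@@H]2CC1 | intermediate (not isolated)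
11 | 8α-methyl derivative of 9 | C/C1=C/CO[C@@]2(C)C=CC(=O)[C@@H](C)[C@@H]2CC1 | intermediate
12 | lithium dienolate of 11 | C/C1=C/CO[C@@]2(C)C=CC(O[Li])=C(C)[C@@H]2CC1 | intermediate (not isolated)
13 | N-methoxy-N-methyl-2-(8β-methyl-9-oxo enone bicycle-8α-yl)acetamide (C11=C12; 13β-Me, 13α-O, 14α-H) | C/C1=C/CO[C@@]2(C)C=CC(=O)[C@@](C)(CC(=O)N(C)OC)[C@@H]2CC1 | intermediate
14 | 11,12-dihydro derivative of 13 (saturated C9 ketone) | C/C1=C/CO[C@@]2(C)CCC(=O)[C@@](C)(CC(=O)N(C)OC)[C@@H]2CC1 | intermediate
15 | 9β-hydroxy derivative of 14 (hydroxy Weinreb amide) | C/C1=C/CO[C@@]2(C)CC[C@H](O)[C@@](C)(CC(=O)N(C)OC)[C@@H]2CC1 | intermediate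
16 | 2,2,6-trimethylcyclohexanone (racemic) | CC1CCCC(C)(C)C1=O | starting material
17 | 2,4,6-triisopropylbenzenesulfonohydrazide | CC(C)c1cc(C(C)C)c(S(=O)(=O)NN)c(C(C)C)c1 | starting material
18 | 2,2,6-trimethylcyclohexanone 2,4,6-triisopropylbenzenesulfonylhydrazone | CC1CCCC(C)(C)C1=NNS(=O)(=O)c1c(C(C)C)cc(C(C)C)cc1C(C)C | intermediate
19 | 2,6,6-trimethylcyclohex-1-en-1-yllithium | [Li]C1=C(C)CCCC1(C)C | intermediate (not isolated)
20 | 9β-hydroxy-13α,19-epoxy-9,10-secocheilantha-5(10),17-dien-6-one (8β-Me, 14α-H) | C/C1=C/CO[C@@]2(C)CC[C@H](O)[C@@](C)(CC(=O)C3=C(C)CCCC3(C)C)[C@@H]2CC1 | intermediate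
21 | O-phenyl thionocarbonate of 20 at the 9β-oxygen | C/C1=C/CO[C@@]2(C)CC[C@H](OC(=S)Oc3ccccc3)[C@@](C)(CC(=O)C3=C(C)CCCC3(C)C)[C@@H]2CC1 | intermediate
22 | 13α,19-epoxycheilanth-17-en-6-one, (5S,8R,9S,10R,13S,14S), 5αH, 9αH | C/C1=C/CO[C@@]2(C)CC[C@@H]3[C@@]4(C)CCCC(C)(C)[C@@H]4C(=O)C[C@@]3(C)[C@@H]2CC1 | intermediate
23 | 13α,19-epoxycheilanth-17-en-6α-ol, (5S,6S,8R,9R,10R,13S,14S) | C/C1=C/CO[C@@]2(C)CC[C@@H]3[C@@]4(C)CCCC(C)(C)[C@@H]4[C@@H](O)C[C@@]3(C)[C@@H]2CC1 | target

Total step count: 16. Longest linear sequence: 15 steps (steps 1–11 and 13–16, from 1 to 23).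

**Steps most likely to fail**

Step 15. The C9 radical may take hydrogen from the stannane before the slow 6-endo addition to the twisted, tetrasubstituted enone, or it may close through a non-chair transition state that gives the cis B/C or 10-epi series. The fallback sets out from 20 and comes back at 22, and it replaces the tin hydride chain by a hydride-free radical–polar crossover. Acylation of 20 with methyl chlorooxoacetate (Et3N, DMAP, CH2Cl2) gives the methyl oxalate F1. Hydrolysis with CsOH (1 equiv, THF/H2O) gives the cesium oxalate F2. Irradiation of F2 (blue LEDs, Ir[dF(CF3)ppy]2(dtbbpy)PF6, DME/DMF, H2O, 60 °C) generates the same C9 radical by oxidation and double decarboxylation; this is the known redox-neutral oxalate conjugate addition of secondary and tertiary alcohols. With no hydrogen-atom donor at high concentration the radical can wait for cyclisation, the cyclised C5 radical is reduced to the enolate by the reduced photocatalyst and protonated by water, and DBU treatment then gives 22.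

Step 5. Intermolecular metathesis (oligomerisation) may compete with the slow closure of the eight-membered ring onto the 1,1-disubstituted alkene. The fallback sets out from 3 and comes back at 6, and it forms the oxocene by a C16–C17 cross-coupling instead of alkene metathesis. Opening of 3 with vinylmagnesium bromide and CuI gives the vinyl carbinol F3. KH and (Z)-1-bromo-3-iodobut-2-ene (from but-2-yn-1-ol) give the iodoalkenyl ether F4. 9-BBN hydroborates only the monosubstituted vinyl group to the B-alkyl borane F5. An intramolecular B-alkyl Suzuki–Miyaura coupling (Pd(dppf)Cl2, AsPh3, Cs2CO3, DMF/THF/H2O, high dilution) then closes the ring with retention of the Z alkene geometry and delivers 6.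

Step 16. Delivery of hydrogen to the open α face may give the axial 6β-alcohol, or the allylic C19–O bond may be cleaved reductively. The fallback sets out from 22 and comes back at 23, and it separates reduction from stereocontrol. NaBH4 in MeOH reduces 22 to the axial 6β-alcohol F6. F6 is then equilibrated with Al(Oi-Pr)3, i-PrOH and a trace of acetone in toluene at reflux (reversible Meerwein–Ponndorf–Verley/Oppenauer hydride transfer). This should convert the epimer strained by three syn-axial methyl groups into the equatorial 6α-alcohol 23 without any electron-transfer reagent.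

**Further compounds**
F1 | step 15 | methyl oxalate of 20 at the 9β-oxygen | C/C1=C/CO[C@@]2(C)CC[C@H](OC(=O)C(=O)OC)[C@@](C)(CC(=O)C3=C(C)CCCC3(C)C)[C@@H]2CC1
F2 | step 15 | cesium oxalate of 20 at the 9β-oxygen | C/C1=C/CO[C@@]2(C)CC[C@H](OC(=O)C(=O)[O-])[C@@](C)(CC(=O)C3=C(C)CCCC3(C)C)[C@@H]2CC1.[Cs+]
F3 | step 5 | (7R,8S)-7-ethenyl-8-methyl-1,4-dioxaspiro[4.5]decan-8-ol | O[C@@]1(C)CCC2(OCCO2)C[C@@H]1C=C
F4 | step 5 | (7R,8S)-7-ethenyl-8-{[(2Z)-3-iodobut-2-en-1-yl]oxy}-8-methyl-1,4-dioxaspiro[4.5]decane | C/C(I)=C/CO[C@@]1(C)CCC2(OCCO2)C[C@@H]1C=C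
F5 | step 5 | 9-BBN adduct of F4 (boron on C16) | C/C(I)=C/CO[C@@]1(C)CCC2(OCCO2)C[C@@H]1CCB1C2CCCC1CCC2
F6 | step 16 | 13α,19-epoxycheilanth-17-en-6β-ol (6-epimer of 23) | C/C1=C/CO[C@@]2(C)CC[C@@H]3[C@@]4(C)CCCC(C)(C)[C@@H]4[C@H](O)C[C@@]3(C)[C@@H]2CC1
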